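**Plan**
Retrosynthesis: the C6'–prenyl bond is cut first (Claisen, back to an ether on O7'), the C4 ketone is traced to a C4–OMe group, ring C is cut at O1–C2 and C3–C4, and the furan ring is cut at O1'–C2' and C3'–C3a' back to 5-iodovanillin.
Enabling feature: ring C is a six-membered oxygen heterocycle fused to the phloroglucinol ring A through O1–C8a and C4–C4a, so O1–C8a–C4a–C4 is a latent ortho-quinone methide; C2 bears a benzofuran-5-yl group whose C5' is para to the furan oxygen O1', so C2–C3 is a latent, polarised vinylarene.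
Forward: the furan ring is built on 5-iodovanillin, O7' is capped as a 1,1-dimethylpropargyl ether (a latent prenyl group) and the aldehyde is methylenated; ring C then closes by [4+2] cycloaddition with the ortho-quinone methide from bis-MOM phloroglucinaldehyde and trimethyl orthoformate.
Endgame: C4–OMe is oxidised to C4=O, the alkyne is semi-hydrogenated, the allyl group is shifted to C6' and the MOM groups are removed.
Stereochemistry: C2 (S), the only stereocentre of the target, is set in the cycloaddition by a chiral phosphate; the C4 centre formed with it is erased by oxidation, and only neutral or acidic steps follow once the ketone exists.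

Key step: step 7

One calibration run settles which enantiomer of the acid delivers the (2S) adduct. Unprimed locants are flavanone locants, primed ones belong to the benzofuran.

**Route**

Step 1
Reactants: 1 2,4,6-trihydroxybenzaldehyde
Product: 2 2-hydroxy-4,6-bis(methoxymethoxy)benzaldehyde
Conditions: MOMCl (2.1 equiv), i-Pr2NEt, CH2Cl2, 0 °C to rt
Reagents that add atoms: chloromethyl methyl ether (MOMCl), COCCl
Why: MOM ether formation (O-alkylation of phenoxides) takes the 4-OH and one ortho OH, while the remaining ortho OH is held in a hydrogen bond to the formyl oxygen and stays free, which is the phenol needed for the quinone methide.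

Step 2
Reactants: 3 5-iodovanillin (4-hydroxy-3-iodo-5-methoxybenzaldehyde); 4 ethynyltrimethylsilane
Product: 6 7-methoxy-2-(trimethylsilyl)-1-benzofuran-5-carbaldehyde, via alkynylphenol 5 (not isolated)
Conditions: Pd(PPh3)2Cl2 (3 mol%), CuI (6 mol%), Et3N, DMF, 60 °C
Reagents that add atoms: none
Why: Sonogashira coupling at the C–I bond gives alkynylphenol 5, whose phenolic oxygen adds to the metal-activated alkyne in a 5-endo-dig heteroannulation that closes the furan ring; any 5 left uncyclised is converted into the same product 7 by the fluoride of step 3.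

Step 3
Reactants: 6 7-methoxy-2-(trimethylsilyl)-1-benzofuran-5-carbaldehyde
Product: 7 7-methoxy-1-benzofuran-5-carbaldehyde
Conditions: TBAF (1.2 equiv), wet THF, rt
Reagents that add atoms: none
Why: Fluoride-mediated protodesilylation cleaves the C2'–Si bond of the 2-silylbenzofuran and leaves the aldehyde and the methyl ether untouched.

Step 4
Reactants: 7 7-methoxy-1-benzofuran-5-carbaldehyde
Product: 8 7-hydroxy-1-benzofuran-5-carbaldehyde
Conditions: BBr3 (2.5 equiv), CH2Cl2, −78 to 0 °C; aqueous work-up
Reagents that add atoms: none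
Why: BBr3 demethylation of the aryl methyl ether proceeds through the aryloxyborane and bromide attack on the methyl group, the aldehyde being only complexed and returned on work-up and the benzofuran tolerating the reagent at low temperature.

Step 5
Reactants: 8 7-hydroxy-1-benzofuran-5-carbaldehyde; 9 3-chloro-3-methylbut-1-yne
Product: 10 7-[(2-methylbut-3-yn-2-yl)oxy]-1-benzofuran-5-carbaldehyde
Conditions: CuCl2·2H2O (1 mol%), DBU, MeCN, 0 °C
Reagents that add atoms: none
Why: Copper-catalysed propargylic etherification (Godfrey conditions) of the phenol with the tertiary propargylic chloride gives the aryl 1,1-dimethylpropargyl ether, which serves as an acid- and oxidant-stable latent prenyl group.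

Step 6
Reactants: 10 7-[(2-methylbut-3-yn-2-yl)oxy]-1-benzofuran-5-carbaldehyde
Product: 11 5-ethenyl-7-[(2-methylbut-3-yn-2-yl)oxy]-1-benzofuran
Conditions: Ph3PCH3Br, KOtBu, THF, 0 °C to rt
Reagents that add atoms: methyltriphenylphosphonium bromide, C[P+](c1ccccc1)(c1ccccc1)c1ccccc1.[Br-]
Why: Wittig methylenation of the non-enolisable aryl aldehyde gives the vinylarene, the ylide being too weak a base to disturb the terminal alkyne.

Step 7
Reactants: 2 2-hydroxy-4,6-bis(methoxymethoxy)benzaldehyde; 11 5-ethenyl-7-[(2-methylbut-3-yn-2-yl)oxy]-1-benzofuran; 12 trimethyl orthoformate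
Product: 15 (2S,4S)-4-methoxy-5,7-bis(methoxymethoxy)-2-{7-[(2-methylbut-3-yn-2-yl)oxy]-1-benzofuran-5-yl}-3,4-dihydro-2H-chromene, via dimethyl acetal 13 (not isolated), via ortho-quinone methide 14 (not isolated)
Conditions: 3,3'-bis(2,4,6-triisopropylphenyl)-1,1'-binaphthyl-2,2'-diyl hydrogen phosphate (10 mol%; enantiomer chosen for the (2S) adduct), 5 Å MS, PhMe, 0 °C
Reagents that add atoms: none
Why: Proposed new method: the acid turns 2 and 12 into acetal 13, which loses methanol to ortho-quinone methide 14 (in its O-protonated form a 2-hydroxyaryl methoxycarbenium ion that is ion-paired with the chiral phosphate and also hydrogen-bonded to it through the phenolic OH), and the vinyl group of 11 adds in an asynchronous inverse-electron-demand hetero-Diels–Alder reaction, C3–C4 forming ahead of O1–C2. The closest known reactions are the racemic acid-promoted assembly of 2,4-cis-4-alkoxyflavans from salicylaldehydes, orthoformates and styrenes and the chiral phosphoric acid catalysed [4+2] cycloadditions of ortho-quinone methides with hydroxystyrenes and enol ethers; what is new is enantiocontrol with a vinylarene that carries no hydrogen-bond donor. Ring C closes in the [4+2] mode (4π heterodiene O1=C8a–C4a=C4 plus the 2π alkene, suprafacial on both partners), the last bond being capture of the C2 benzylic cation by O1. C2 is set by the phosphate, which shields one face of the bound heterodiene so that the alkene adds on the open face; C4 follows from the E geometry of 14 and an endo approach of the aryl group (2,4-cis) and is of no consequence, since step 8 removes it. Regioselectivity is secured by the furan oxygen O1' para to the vinyl group, which stabilises positive charge at the future C2; chemoselectivity over the furan 2,3-double bond, the alkyne and the MOM acetals rests on the higher nucleophilicity of the para-oxygenated styrene and on the weak acid, and the sieves take up methanol to suppress interception of the cation.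

Step 8
Reactants: 15 (2S,4S)-4-methoxy-5,7-bis(methoxymethoxy)-2-{7-[(2-methylbut-3-yn-2-yl)oxy]-1-benzofuran-5-yl}-3,4-dihydro-2H-chromene
Product: 16 (2S)-5,7-bis(methoxymethoxy)-2-{7-[(2-methylbut-3-yn-2-yl)oxy]-1-benzofuran-5-yl}-2,3-dihydro-4H-chromen-4-one
Conditions: DDQ (1.3 equiv), CH2Cl2/pH 7 phosphate buffer (10:1), 0 °C
Reagents that add atoms: water, O
Why: DDQ oxidation of an electron-rich benzylic methyl ether, the reaction that underlies PMB and DMB ether cleavage, removes hydride from C4–H (activated by OMe and by the ortho- and para-oxygens of ring A), and water turns the resulting oxocarbenium ion into the ketone with loss of methanol, so that both C4 epimers converge while C2, the alkyne and the buffered MOM groups are untouched.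

Step 9
Reactants: 16 (2S)-5,7-bis(methoxymethoxy)-2-{7-[(2-methylbut-3-yn-2-yl)oxy]-1-benzofuran-5-yl}-2,3-dihydro-4H-chromen-4-one
Product: 17 (2S)-5,7-bis(methoxymethoxy)-2-{7-[(2-methylbut-3-en-2-yl)oxy]-1-benzofuran-5-yl}-2,3-dihydro-4H-chromen-4-one
Conditions: H2 (1 atm), Pd/CaCO3 poisoned with Pb(OAc)2 (Lindlar catalyst), quinoline, EtOAc, rt
Reagents that add atoms: none
Why: Lindlar semi-hydrogenation reduces the terminal alkyne to the alkene and, with the poisoned catalyst, leaves the benzofuran 2,3-double bond, the ketone and the benzylic C2–O1 bond alone.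

Step 10
Reactants: 17 (2S)-5,7-bis(methoxymethoxy)-2-{7-[(2-methylbut-3-en-2-yl)oxy]-1-benzofuran-5-yl}-2,3-dihydro-4H-chromen-4-one
Product: 19 (2S)-2-[7-hydroxy-6-(3-methylbut-2-en-1-yl)-1-benzofuran-5-yl]-5,7-bis(methoxymethoxy)-2,3-dihydro-4H-chromen-4-one, via ortho-dienone 18 (not isolated)
Conditions: PhMe, 110 °C, sealed tube
Reagents that add atoms: none
Why: Aromatic Claisen rearrangement of the aryl 1,1-dimethylallyl ether delivers the allyl group, inverted to prenyl, to C6', the only free ortho position (C7a' is the ring-fusion carbon), and dienone 18 enolises to the phenol; with no base present ring C has no easy retro-oxa-Michael pathway and C2 should stay (S).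

Step 11
Reactants: 19 (2S)-2-[7-hydroxy-6-(3-methylbut-2-en-1-yl)-1-benzofuran-5-yl]-5,7-bis(methoxymethoxy)-2,3-dihydro-4H-chromen-4-one
Product: 20 (2S)-5,7-dihydroxy-2-[7-hydroxy-6-(3-methylbut-2-en-1-yl)-1-benzofuran-5-yl]-2,3-dihydro-4H-chromen-4-one
Conditions: 3 M aq HCl, MeOH, 45 °C
Reagents that add atoms: none
Why: Acid-catalysed acetal exchange with methanol removes both MOM groups, and under dilute acid flavanones keep their C2 configuration and the prenylphenol should not cyclise.

**Compound list**
1 | 2,4,6-trihydroxybenzaldehyde | O=Cc1c(O)cc(O)cc1O | starting material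
2 | 2-hydroxy-4,6-bis(methoxymethoxy)benzaldehyde | O=Cc1c(O)cc(OCOC)cc1OCOC | intermediate
3 | 5-iodovanillin (4-hydroxy-3-iodo-5-methoxybenzaldehyde) | COc1cc(C=O)cc(I)c1O | starting material
4 | ethynyltrimethylsilane | C#C[Si](C)(C)C | starting material
5 | 4-hydroxy-3-methoxy-5-[(trimethylsilyl)ethynyl]benzaldehyde | COc1cc(C=O)cc(C#C[Si](C)(C)C)c1O | intermediate (not isolated)
6 | 7-methoxy-2-(trimethylsilyl)-1-benzofuran-5-carbaldehyde | COc1cc(C=O)cc2cc([Si](C)(C)C)oc12 | intermediate
7 | 7-methoxy-1-benzofuran-5-carbaldehyde | COc1cc(C=O)cc2ccoc12 | intermediate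
8 | 7-hydroxy-1-benzofuran-5-carbaldehyde | O=Cc1cc(O)c2occc2c1 | intermediate
9 | 3-chloro-3-methylbut-1-yne | CC(C)(Cl)C#C | starting material
10 | 7-[(2-methylbut-3-yn-2-yl)oxy]-1-benzofuran-5-carbaldehyde | O=Cc1cc(OC(C)(C)C#C)c2occc2c1 | intermediate
11 | 5-ethenyl-7-[(2-methylbut-3-yn-2-yl)oxy]-1-benzofuran | C=Cc1cc(OC(C)(C)C#C)c2occc2c1 | intermediate
12 | trimethyl orthoformate | COC(OC)OC | starting material
13 | 2-(dimethoxymethyl)-3,5-bis(methoxymethoxy)phenol | COC(OC)c1c(O)cc(OCOC)cc1OCOC | intermediate (not isolated)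
14 | (6E)-6-(methoxymethylidene)-3,5-bis(methoxymethoxy)cyclohexa-2,4-dien-1-one | CO/C=C1/C(=O)C=C(OCOC)C=C1OCOC | intermediate (not isolated)
15 | (2S,4S)-4-methoxy-5,7-bis(methoxymethoxy)-2-{7-[(2-methylbut-3-yn-2-yl)oxy]-1-benzofuran-5-yl}-3,4-dihydro-2H-chromene (2,4-cis) | CO[C@H]1C[C@@H](c2cc(OC(C)(C)C#C)c3occc3c2)Oc2cc(OCOC)cc(OCOC)c21 | intermediate
16 | (2S)-5,7-bis(methoxymethoxy)-2-{7-[(2-methylbut-3-yn-2-yl)oxy]-1-benzofuran-5-yl}-2,3-dihydro-4H-chromen-4-one | O=C1C[C@@H](c2cc(OC(C)(C)C#C)c3occc3c2)Oc2cc(OCOC)cc(OCOC)c21 | intermediate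
17 | (2S)-5,7-bis(methoxymethoxy)-2-{7-[(2-methylbut-3-en-2-yl)oxy]-1-benzofuran-5-yl}-2,3-dihydro-4H-chromen-4-one | O=C1C[C@@H](c2cc(OC(C)(C)C=C)c3occc3c2)Oc2cc(OCOC)cc(OCOC)c21 | intermediate
18 | (2S)-5,7-bis(methoxymethoxy)-2-[6-(3-methylbut-2-en-1-yl)-7-oxo-6,7-dihydro-1-benzofuran-5-yl]-2,3-dihydro-4H-chromen-4-one (either configuration at C6') | CC(C)=CCC1C(=O)c2occc2C=C1[C@@H]1CC(=O)c2c(OCOC)cc(OCOC)cc2O1 | intermediate (not isolated)
19 | (2S)-2-[7-hydroxy-6-(3-methylbut-2-en-1-yl)-1-benzofuran-5-yl]-5,7-bis(methoxymethoxy)-2,3-dihydro-4H-chromen-4-one | CC(C)=CCc1c([C@@H]2CC(=O)c3c(OCOC)cc(OCOC)cc3O2)cc2ccoc2c1O | intermediate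
20 | (2S)-5,7-dihydroxy-2-[7-hydroxy-6-(3-methylbut-2-en-1-yl)-1-benzofuran-5-yl]-2,3-dihydro-4H-chromen-4-one | CC(C)=CCc1c([C@@H]2CC(=O)c3c(O)cc(O)cc3O2)cc2ccoc2c1O | target

**Count**
Total: 11 steps. Longest linear sequence: 10 steps (3 to 20, steps 2 to 11); step 1 supplies the second partner of the cycloaddition.

**Steps most likely to fail**

Step 7. Facial discrimination may be poor, because the vinylarene has no hydrogen-bond donor to fix it to the phosphate, and a racemic background addition may compete. The fallback uses known chemistry and takes the stereocentre from a resolution instead of from the catalyst. It sets out from 2, 11 and 12: the cycloaddition is run in its established racemic form with an achiral acid (diphenyl hydrogen phosphate, PhMe, rt) to give the racemic 2,4-cis adduct F1. DDQ under the conditions of step 8 then gives the racemic ketone F2. Noyori asymmetric transfer hydrogenation (RuCl(p-cymene)[(R,R)-TsDPEN] or its mirror image, whichever consumes the (2R)-ketone, HCO2H/Et3N, EtOAc, rt, stopped near half conversion) acts as a kinetic resolution. It reduces the (2R)-ketone to the (2R,4R)-cis-flavan-4-ol F3 and leaves the (2S)-ketone, which is separated by chromatography. The route is rejoined at 16.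

Step 8. Hydride may be abstracted at C2–H (benzylic to the benzofuran) instead of C4–H, or the oxidation may stall if C4–H cannot align with the π system of ring A. The fallback replaces hydride abstraction by ionisation followed by alcohol oxidation. It sets out from 15: PPTS in acetone/H2O at rt exchanges the C4 methoxy group for hydroxyl and gives the (2S)-flavan-4-ol F4 as a mixture of C4 epimers. Dess–Martin periodinane (NaHCO3, CH2Cl2, rt) oxidises it to the ketone. The route is rejoined at 16.

Step 10. On heating the ketone, ring C may open and reclose through the 2'-hydroxychalcone (retro-oxa-Michael, then oxa-Michael), eroding the C2 configuration, and crowding at C6' may slow the shift. The fallback moves the rearrangement to the flavan level, where ring C cannot open. It sets out from 15: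
- Lindlar semi-hydrogenation as in step 9 gives the 1,1-dimethylallyl ether F5.
- Heating in PhMe at 110 °C gives, through the ortho-dienone F6 (not isolated), the 6'-prenyl-7'-phenol F7.
- MOMCl/i-Pr2NEt in CH2Cl2 caps the phenol as the tris-MOM ether F8, so that DDQ cannot cyclise the prenylphenol to a chromene.
- DDQ in CH2Cl2/pH 7 buffer at 0 °C gives the tris-MOM flavanone F9.
- 3 M aq HCl in MeOH at 45 °C removes the three MOM groups.

The route is rejoined at 20.

**Further compounds**
F1 | step 7 | racemic 2,4-cis-4-methoxy-5,7-bis(methoxymethoxy)-2-{7-[(2-methylbut-3-yn-2-yl)oxy]-1-benzofuran-5-yl}-3,4-dihydro-2H-chromene | COC1CC(c2cc(OC(C)(C)C#C)c3occc3c2)Oc2cc(OCOC)cc(OCOC)c21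
F2 | step 7 | racemic 5,7-bis(methoxymethoxy)-2-{7-[(2-methylbut-3-yn-2-yl)oxy]-1-benzofuran-5-yl}-2,3-dihydro-4H-chromen-4-one | O=C1CC(c2cc(OC(C)(C)C#C)c3occc3c2)Oc2cc(OCOC)cc(OCOC)c21
F3 | step 7 | (2R,4R)-5,7-bis(methoxymethoxy)-2-{7-[(2-methylbut-3-yn-2-yl)oxy]-1-benzofuran-5-yl}-3,4-dihydro-2H-chromen-4-ol (2,4-cis) | O[C@@H]1C[C@H](c2cc(OC(C)(C)C#C)c3occc3c2)Oc2cc(OCOC)cc(OCOC)c21
F4 | step 8 | (2S)-5,7-bis(methoxymethoxy)-2-{7-[(2-methylbut-3-yn-2-yl)oxy]-1-benzofuran-5-yl}-3,4-dihydro-2H-chromen-4-ol (both C4 epimers) | OC1C[C@@H](c2cc(OC(C)(C)C#C)c3occc3c2)Oc2cc(OCOC)cc(OCOC)c21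
F5 | step 10 | (2S,4S)-4-methoxy-5,7-bis(methoxymethoxy)-2-{7-[(2-methylbut-3-en-2-yl)oxy]-1-benzofuran-5-yl}-3,4-dihydro-2H-chromene | CO[C@H]1C[C@@H](c2cc(OC(C)(C)C=C)c3occc3c2)Oc2cc(OCOC)cc(OCOC)c21
F6 | step 10 | 5-[(2S,4S)-4-methoxy-5,7-bis(methoxymethoxy)-3,4-dihydro-2H-chromen-2-yl]-6-(3-methylbut-2-en-1-yl)-1-benzofuran-7(6H)-one (not isolated) | CO[C@H]1C[C@@H](C2=Cc3ccoc3C(=O)C2CC=C(C)C)Oc2cc(OCOC)cc(OCOC)c21
F7 | step 10 | 5-[(2S,4S)-4-methoxy-5,7-bis(methoxymethoxy)-3,4-dihydro-2H-chromen-2-yl]-6-(3-methylbut-2-en-1-yl)-1-benzofuran-7-ol | CO[C@H]1C[C@@H](c2cc3ccoc3c(O)c2CC=C(C)C)Oc2cc(OCOC)cc(OCOC)c21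
F8 | step 10 | (2S,4S)-4-methoxy-5,7-bis(methoxymethoxy)-2-[7-(methoxymethoxy)-6-(3-methylbut-2-en-1-yl)-1-benzofuran-5-yl]-3,4-dihydro-2H-chromene | CO[C@H]1C[C@@H](c2cc3ccoc3c(OCOC)c2CC=C(C)C)Oc2cc(OCOC)cc(OCOC)c21
F9 | step 10 | (2S)-5,7-bis(methoxymethoxy)-2-[7-(methoxymethoxy)-6-(3-methylbut-2-en-1-yl)-1-benzofuran-5-yl]-2,3-dihydro-4H-chromen-4-one | O=C1C[C@@H](c2cc3ccoc3c(OCOC)c2CC=C(C)C)Oc2cc(OCOC)cc(OCOC)c21
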